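1. Start from a ratio: in the north-east run, with substrate already at 0% at 0.250 d, target fell from 63% to 3% by 1.67 d, a factor of 21.0. Use it to decide whether the next row keeps its charges, its hold of 6.0 d and the percent reading, whose scatter is 2 percentage points.

| flask | substrate | remark | time |
|---|---|---|---|
| north-east | 0.0096 M | run made earlier |  |
| ochre | 0.012 M |  | 6.0 d |
| grey | 0.025 M |  | 6.0 d |
| blue | 0.050 M |  | 6.0 d |
| amber | 0.10 M |  | 6.0 d |
| teal | 0.20 M |  | 6.0 d |

north-east run (percent of the substrate charged)

| time / d | target / % | substrate / % |
|---|---|---|
| 0.250 | 63 | 0 |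
| 0.417 | 37 | 0 |
| 0.833 | 11 | 0 |
| 1.67 | 3 | 0 |
| 3.00 | 2 | 0 |

(readings scatter by 2 percentage points)

- the earlier runs were read with a standard deviation of 2 percentage points
- steps under discussion: target -> over-reaction product; substrate -> target; substrate <-> dormant form
- "hardly changes" means that all values lie within two and a half points (for a concentration: within two and a half percent of the largest)

1. [target] at the end for ochre, grey, blue, amber, teal, in this order
2. the course of these numbers from the first flask to the last (falls all the way / hardly changes / falls, then rises / rises, then falls / rises all the way)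

2. Solve the early end. Substrate reads 0% at the first reading, so take that reading of target as the start of a plain decay.

3. Solve the late end. Assume first-order loss of target and read the rate from the ratio: 2.14 d⁻¹. The readings from 63% to 11% give 2.99 d⁻¹, which is faster, so treat the first rate as the slow reading.

4. Join the ends. My reckoning gives 2.79 × 10⁻⁶ as the survivor share, the estimated share of the charge still standing as target at the end of the hold. For teal that is 5.58 × 10⁻⁷ M, while 2 points of teal's charge is 0.00400 M, far more. This assumes first-order loss holds at teal's charge, 20.8 times the north-east charge. Decide: keep the charges and the hold, but do not expect the percent reading to show this row.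

5. The forecast differs from my reckoning: 1.000 × 10⁻⁴ M, 2.000 × 10⁻⁴ M, 5.000 × 10⁻⁴ M, 0.002 M, 0.07 M, course rises all the way, on the ground “so the removal looks saturable”. Its teal value stands above my estimate for teal.

6. The flasks give 4.06 × 10⁻⁹ M, 8.56 × 10⁻⁹ M, 1.75 × 10⁻⁸ M, 3.62 × 10⁻⁸ M, 7.68 × 10⁻⁸ M, course rises all the way.

    target → over-reaction product (k = 0.104 h⁻¹)
    substrate → target, rate k2*[substrate]/(1 + ([substrate]/sat2)) (24.2 mM, k = 4.12 h⁻¹)
    substrate ⇌ dormant form (K = 1.30, k = 1.10 h⁻¹)

In ochre, the half-life of target by its passing into over-reaction product is 0.28 d, short against the hold of 6.0 d, and over-reaction product stands at >99.9% at 6.00 d. Ochre's 4.06 × 10⁻⁹ M is 3.38 × 10⁻⁷ of its charge, under the survivor share of 2.79 × 10⁻⁶, and teal's 7.68 × 10⁻⁸ M is 3.84 × 10⁻⁷ of its charge, also under it.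

The runs stem from a simulated flask with constants of no real substance.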